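Ring A contains a γ,δ-unsaturated ester, C19(=O)–C4–C5–C10=C1, the retron of a Claisen rearrangement, and because C1 and C4 are also linked through C2–C3 the allylic ester precursor is a δ-lactone. The key step is therefore an Ireland–Claisen rearrangement of a 3-methyl-6-(cyclohexenyl)oxan-2-one that already carries ring B with C8 and C9: through an enforced boat transition state it closes ring A at C4–C5, creates the quaternary C4 and the C5 stereocentre by chirality transfer from the lactone carbinol carbon, and sets the C1=C10 alkene in one operation. Ring B comes from an asymmetric conjugate addition–allylation; the allyl group is elaborated to the side chain last.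

Key step: step 6

Numbering used: ring A = C1–C2–C3–C4–C5–C10, ring B = C5–C6–C7–C8–C9–C10; C4 carries CH3 and the ester carbon (called C19), C8 carries CH3, C9 carries CH3 and the chain C11–C15 (CH3 on C13, propanoate oxygen on C15).

Assumption: the sense of induction of the phosphoramidite ligand in step 1 is assigned by analogy with additions to cyclohex-2-enone; the antipodal ligand is used if the opposite sense is found.

Step 1
Reactants: 1 2-methylcyclohex-2-en-1-one
Product: 3 (2S,3R)-2,3-dimethyl-2-(prop-2-en-1-yl)cyclohexan-1-one, via aluminium enolate 2 (not isolated)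
Conditions: Me3Al, Cu(O2CC4H3S) (copper thiophene-2-carboxylate, 2 mol %), (R)-BINOL-derived N,N-bis[(S)-1-phenylethyl]phosphoramidite (4 mol %), Et2O, −30 °C; then MeLi, allyl iodide, THF/DMPU, −30 → 0 °C
Reagents that add atoms: trimethylaluminium C[Al](C)C; allyl iodide C=CCI
Why: Copper-catalysed asymmetric conjugate addition sets C3 (C8 of the target) by ligand control, and the ate-activated enolate should then be C-allylated anti to the new C3 methyl group, which sets the quaternary C2 (C9) with the two methyl groups cis (tandem conjugate addition–enolate alkylation).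

Step 2
Reactants: 3 (2S,3R)-2,3-dimethyl-2-(prop-2-en-1-yl)cyclohexan-1-one
Product: 4 N'-[(2S,3R)-2,3-dimethyl-2-(prop-2-en-1-yl)cyclohexylidene]-2,4,6-tri(propan-2-yl)benzenesulfonohydrazide
Conditions: 2,4,6-triisopropylbenzenesulfonohydrazide, HCl (cat.), THF, rt
Reagents that add atoms: 2,4,6-tri(propan-2-yl)benzenesulfonohydrazide NNS(=O)(=O)c1c(C(C)C)cc(C(C)C)cc1C(C)C
Why: Acid-catalysed condensation of the ketone with the sulfonohydrazide should give the trisylhydrazone needed for a Shapiro reaction without touching a stereocentre.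

Step 3
Reactants: 4 trisylhydrazone of step 2; 5 methyl 5-chloro-5-oxopentanoate
Product: 8 methyl 5-[(5R,6S)-5,6-dimethyl-6-(prop-2-en-1-yl)cyclohex-1-en-1-yl]-5-oxopentanoate, via alkenyllithium 6 (not isolated), via alkenylzinc chloride 7 (not isolated)
Conditions: n-BuLi (2.2 equiv), THF, −78 → 0 °C; ZnCl2, −78 → 0 °C; then 5, Pd(PPh3)4 (5 mol %), 0 °C → rt
Reagents that add atoms: none
Why: The Shapiro reaction (double deprotonation at the only α-CH2, loss of sulfinate and N2) should give the alkenyllithium regiospecifically, and transmetalation to zinc followed by palladium-catalysed Negishi acylation with the acid chloride should give the enone without attack on the methyl ester.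

Step 4
Reactants: 8 enone ester of step 3
Product: 10 (6R)-6-[(5R,6S)-5,6-dimethyl-6-(prop-2-en-1-yl)cyclohex-1-en-1-yl]oxan-2-one, via hydroxy ester 9 (not isolated)
Conditions: (S)-1-methyl-3,3-diphenyltetrahydro-1H,3H-pyrrolo[1,2-c][1,3,2]oxazaborole ((S)-Me-CBS, 20 mol %), catecholborane, toluene, −78 °C; then pyridinium p-toluenesulfonate (cat.), toluene, 60 °C
Reagents that add atoms: none
Why: In the CBS reduction the branched alkenyl group acts as the large substituent, so the (S)-catalyst should deliver the (R)-allylic alcohol under catalyst control, and acid-catalysed lactonisation of the δ-hydroxy ester then closes the oxan-2-one, whose minor carbinol epimer is a diastereomer that can be removed here.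

Step 5
Reactants: 10 lactone of step 4
Product: 11 (6R)-6-[(5R,6S)-5,6-dimethyl-6-(prop-2-en-1-yl)cyclohex-1-en-1-yl]-3-methyloxan-2-one (both C3 epimers)
Conditions: LiN(iPr)2, THF, −78 °C; MeI, −78 → −40 °C
Reagents that add atoms: iodomethane CI
Why: Alkylation of the lactone lithium enolate with iodomethane installs the future C4 methyl group, and the configuration at C3 is irrelevant because it is erased on enolisation in step 6.

Step 6
Reactants: 11 3-methyl lactone of step 5
Product: 14 (1S,5S,6R,8aR)-1,5,6-trimethyl-5-(prop-2-en-1-yl)-1,2,3,5,6,7,8,8a-octahydronaphthalene-1-carboxylic acid, via silyl ketene acetal 12 (not isolated), via silyl ester 13 (not isolated)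
Conditions: LiN(iPr)2, THF, −78 °C; t-BuMe2SiCl, DMPU, −78 → 0 °C; toluene, 110 °C; then 1 M HCl, THF, rt
Reagents that add atoms: none
Why: Enolisation at C3 and O-silylation give the ring-constrained silyl ketene acetal 12, whose C4=C19(OSi)–O–C1–C10=C5 array undergoes a concerted suprafacial [3,3]-sigmatropic shift on heating: the C4–C5 bond forms, the lactone C1–O bond breaks and the alkene moves to C1=C10, after which silyl ester 13 is hydrolysed. The closest known reaction type is the Ireland–Claisen rearrangement of 6-alkenyl δ-lactone silyl ketene acetals to cyclohexenecarboxylic acids. Ring A (C4–C3–C2–C1=C10–C5) is closed by the sigmatropic bond formation itself, and because C2–C3 tie C1 to C4 the pericyclic array can only adopt a boat, bicyclo[2.2.2]octane-like transition state. C5 is set by chirality transfer from the carbinol carbon (6R in 11 gives 5R, the new bond forming on the alkene face that carried the C1–O bond), and C4 is set by the ring-fixed enolate geometry within that boat, which places the carboxyl trans and the methyl cis to H5 (4S). The selectivity needed is bond formation on the ring-B face syn to the C9 allyl group, and this is secured by the catalyst-derived carbinol configuration and the stereospecificity of the shift, not by the weak bias of C9; both C3 epimers of 11 converge on the same ketene acetal, and the alkene position is fixed by the mechanism.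

Step 7
Reactants: 14 acid of step 6
Product: 15 methyl (1S,5S,6R,8aR)-1,5,6-trimethyl-5-(prop-2-en-1-yl)-1,2,3,5,6,7,8,8a-octahydronaphthalene-1-carboxylate
Conditions: MeI, K2CO3, DMF, rt
Reagents that add atoms: iodomethane CI
Why: O-Alkylation of the carboxylate (SN2 on iodomethane) is insensitive to the hindrance of the neopentyl-type acid and leaves all stereocentres untouched.

Step 8
Reactants: 15 methyl ester of step 7
Product: 17 methyl (1S,5S,6R,8aR)-5-(3-hydroxypropyl)-1,5,6-trimethyl-1,2,3,5,6,7,8,8a-octahydronaphthalene-1-carboxylate, via alkylborane 16 (not isolated)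
Conditions: 9-BBN, THF, 0 °C → rt; then NaOH, H2O2, 0 °C
Reagents that add atoms: hydrogen peroxide OO
Why: Hydroboration with the bulky 9-BBN should be selective for the monosubstituted allyl alkene over the hindered trisubstituted C1=C10 alkene and place boron at the terminal carbon, and oxidation then gives the primary alcohol (anti-Markovnikov hydroboration–oxidation).

Step 9
Reactants: 17 primary alcohol of step 8
Product: 18 methyl (1S,5S,6R,8aR)-1,5,6-trimethyl-5-(3-oxopropyl)-1,2,3,5,6,7,8,8a-octahydronaphthalene-1-carboxylate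
Conditions: Dess–Martin periodinane, NaHCO3, CH2Cl2, rt
Reagents that add atoms: none
Why: Dess–Martin oxidation should give the aldehyde under buffered, non-epimerising conditions that leave both alkenes and the ester alone.

Step 10
Reactants: 18 aldehyde of step 9
Product: 19 methyl (1S,5S,6R,8aR)-5-(but-3-yn-1-yl)-1,5,6-trimethyl-1,2,3,5,6,7,8,8a-octahydronaphthalene-1-carboxylate
Conditions: dimethyl (1-diazo-2-oxopropyl)phosphonate, K2CO3, MeOH, 0 °C → rt
Reagents that add atoms: dimethyl (1-diazo-2-oxopropyl)phosphonate COP(=O)(OC)C(=[N+]=[N-])C(C)=O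
Why: Ohira–Bestmann homologation converts the aldehyde into the terminal alkyne with one added carbon under carbonate conditions in which the methyl ester can only transesterify to itself.

Step 11
Reactants: 19 alkyne of step 10
Product: 21 methyl (1S,5S,6R,8aR)-5-[(3E)-5-hydroxy-3-methylpent-3-en-1-yl]-1,5,6-trimethyl-1,2,3,5,6,7,8,8a-octahydronaphthalene-1-carboxylate, via alkenylalane 20 (not isolated)
Conditions: Me3Al, (C5H5)2ZrCl2 (25 mol %), CH2Cl2, 0 °C → rt; volatiles removed; n-BuLi, THF/hexane, −78 °C; (CH2O)n, −78 °C → rt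
Reagents that add atoms: trimethylaluminium C[Al](C)C; formaldehyde (as paraformaldehyde) C=O
Why: Zirconium-catalysed carboalumination (Negishi) adds methyl and aluminium syn across the terminal alkyne with methyl at the internal carbon, and the derived alkenylalanate should react with formaldehyde with retention to give the (E)-3-methylallylic alcohol, the hindered C4 ester being expected to survive.

Step 12
Reactants: 21 allylic alcohol of step 11
Product: 22 methyl (1S,5S,6R,8aR)-1,5,6-trimethyl-5-[(3E)-3-methyl-5-(propanoyloxy)pent-3-en-1-yl]-1,2,3,5,6,7,8,8a-octahydronaphthalene-1-carboxylate (CNP0279628.1)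
Conditions: propanoyl chloride, pyridine, CH2Cl2, 0 °C
Reagents that add atoms: propanoyl chloride CCC(=O)Cl
Why: Acylation of the primary allylic alcohol (nucleophilic acyl substitution) should give the propanoate without touching the hindered methyl ester.

Compound list
1 | 2-methylcyclohex-2-en-1-one | CC1=CCCCC1=O | starting material
2 | dimethyl{[(3R)-2,3-dimethylcyclohex-1-en-1-yl]oxy}alumane (aluminium enolate) | CC1=C(O[Al](C)C)CCC[C@H]1C | intermediate (not isolated)
3 | (2S,3R)-2,3-dimethyl-2-(prop-2-en-1-yl)cyclohexan-1-one | C=CC[C@]1(C)C(=O)CCC[C@H]1C | intermediate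
4 | N'-[(2S,3R)-2,3-dimethyl-2-(prop-2-en-1-yl)cyclohexylidene]-2,4,6-tri(propan-2-yl)benzenesulfonohydrazide (C=N geometry not defined) | C=CC[C@]1(C)C(=NNS(=O)(=O)c2c(C(C)C)cc(C(C)C)cc2C(C)C)CCC[C@H]1C | intermediate
5 | methyl 5-chloro-5-oxopentanoate | COC(=O)CCCC(Cl)=O | starting material
6 | [(5R,6S)-5,6-dimethyl-6-(prop-2-en-1-yl)cyclohex-1-en-1-yl]lithium | C=CC[C@]1(C)C([Li])=CCC[C@H]1C | intermediate (not isolated)
7 | chloro[(5R,6S)-5,6-dimethyl-6-(prop-2-en-1-yl)cyclohex-1-en-1-yl]zinc | C=CC[C@]1(C)C([Zn]Cl)=CCC[C@H]1C | intermediate (not isolated)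
8 | methyl 5-[(5R,6S)-5,6-dimethyl-6-(prop-2-en-1-yl)cyclohex-1-en-1-yl]-5-oxopentanoate | C=CC[C@]1(C)C(C(=O)CCCC(=O)OC)=CCC[C@H]1C | intermediate
9 | methyl (5R)-5-[(5R,6S)-5,6-dimethyl-6-(prop-2-en-1-yl)cyclohex-1-en-1-yl]-5-hydroxypentanoate | C=CC[C@]1(C)C([C@H](O)CCCC(=O)OC)=CCC[C@H]1C | intermediate (not isolated)
10 | (6R)-6-[(5R,6S)-5,6-dimethyl-6-(prop-2-en-1-yl)cyclohex-1-en-1-yl]oxan-2-one | C=CC[C@]1(C)C([C@H]2CCCC(=O)O2)=CCC[C@H]1C | intermediate
11 | (6R)-6-[(5R,6S)-5,6-dimethyl-6-(prop-2-en-1-yl)cyclohex-1-en-1-yl]-3-methyloxan-2-one (both C3 epimers) | C=CC[C@]1(C)C([C@H]2CCC(C)C(=O)O2)=CCC[C@H]1C | intermediate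
12 | tert-butyl({(2R)-2-[(5R,6S)-5,6-dimethyl-6-(prop-2-en-1-yl)cyclohex-1-en-1-yl]-5-methyl-3,4-dihydro-2H-pyran-6-yl}oxy)dimethylsilane | C=CC[C@]1(C)C([C@H]2CCC(C)=C(O[Si](C)(C)C(C)(C)C)O2)=CCC[C@H]1C | intermediate (not isolated)
13 | tert-butyldimethylsilyl (1S,5S,6R,8aR)-1,5,6-trimethyl-5-(prop-2-en-1-yl)-1,2,3,5,6,7,8,8a-octahydronaphthalene-1-carboxylate | C=CC[C@]1(C)C2=CCC[C@](C)(C(=O)O[Si](C)(C)C(C)(C)C)[C@@H]2CC[C@H]1C | intermediate (not isolated)
14 | (1S,5S,6R,8aR)-1,5,6-trimethyl-5-(prop-2-en-1-yl)-1,2,3,5,6,7,8,8a-octahydronaphthalene-1-carboxylic acid | C=CC[C@]1(C)C2=CCC[C@](C)(C(=O)O)[C@@H]2CC[C@H]1C | intermediate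
15 | methyl (1S,5S,6R,8aR)-1,5,6-trimethyl-5-(prop-2-en-1-yl)-1,2,3,5,6,7,8,8a-octahydronaphthalene-1-carboxylate | C=CC[C@]1(C)C2=CCC[C@](C)(C(=O)OC)[C@@H]2CC[C@H]1C | intermediate
16 | methyl (1S,5S,6R,8aR)-5-[3-(9-borabicyclo[3.3.1]nonan-9-yl)propyl]-1,5,6-trimethyl-1,2,3,5,6,7,8,8a-octahydronaphthalene-1-carboxylate | C(CC[C@]1(C)C2=CCC[C@](C)(C(=O)OC)[C@@H]2CC[C@H]1C)B1C2CCCC1CCC2 | intermediate (not isolated)
17 | methyl (1S,5S,6R,8aR)-5-(3-hydroxypropyl)-1,5,6-trimethyl-1,2,3,5,6,7,8,8a-octahydronaphthalene-1-carboxylate | OCCC[C@]1(C)C2=CCC[C@](C)(C(=O)OC)[C@@H]2CC[C@H]1C | intermediate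
18 | methyl (1S,5S,6R,8aR)-1,5,6-trimethyl-5-(3-oxopropyl)-1,2,3,5,6,7,8,8a-octahydronaphthalene-1-carboxylate | O=CCC[C@]1(C)C2=CCC[C@](C)(C(=O)OC)[C@@H]2CC[C@H]1C | intermediate
19 | methyl (1S,5S,6R,8aR)-5-(but-3-yn-1-yl)-1,5,6-trimethyl-1,2,3,5,6,7,8,8a-octahydronaphthalene-1-carboxylate | C#CCC[C@]1(C)C2=CCC[C@](C)(C(=O)OC)[C@@H]2CC[C@H]1C | intermediate
20 | methyl (1S,5S,6R,8aR)-5-[(3E)-4-(dimethylalumanyl)-3-methylbut-3-en-1-yl]-1,5,6-trimethyl-1,2,3,5,6,7,8,8a-octahydronaphthalene-1-carboxylate | C[Al](C)/C=C(\C)CC[C@]1(C)C2=CCC[C@](C)(C(=O)OC)[C@@H]2CC[C@H]1C | intermediate (not isolated)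
21 | methyl (1S,5S,6R,8aR)-5-[(3E)-5-hydroxy-3-methylpent-3-en-1-yl]-1,5,6-trimethyl-1,2,3,5,6,7,8,8a-octahydronaphthalene-1-carboxylate | OC/C=C(\C)CC[C@]1(C)C2=CCC[C@](C)(C(=O)OC)[C@@H]2CC[C@H]1C | intermediate
22 | methyl (1S,5S,6R,8aR)-1,5,6-trimethyl-5-[(3E)-3-methyl-5-(propanoyloxy)pent-3-en-1-yl]-1,2,3,5,6,7,8,8a-octahydronaphthalene-1-carboxylate | CCC(=O)OC/C=C(\C)CC[C@]1(C)C2=CCC[C@](C)(C(=O)OC)[C@@H]2CC[C@H]1C | target

Total step count: 12. Longest linear sequence: 12 steps (1 → 22).

Steps most likely to fail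

Step 6. The congested boat transition state (C4 methyl over C6, silyloxy group over C9) may be reached too slowly, so that the ketene acetal is lost by C-silylation, hydrolysis or elimination before it rearranges. The fallback closes the same ring by an oxidative radical cyclisation. It sets out from hydrazone 4: Shapiro reaction (n-BuLi) with trapping of the alkenyllithium by paraformaldehyde should give the allylic alcohol [(5R,6S)-5,6-dimethyl-6-(prop-2-en-1-yl)cyclohex-1-en-1-yl]methanol F1; CBr4/PPh3 should give the allylic bromide F2; alkylation of the dianion of methyl 2-methyl-3-oxobutanoate (NaH, then n-BuLi) at its terminal carbon should give the β-keto ester F3. Mn(OAc)3·2H2O and Cu(OAc)2·H2O in AcOH should then effect 6-endo cyclisation of the α-keto ester radical onto C5 and oxidative elimination to the C1=C10 alkene, giving the bicyclic 3-oxo ester F4 with the ester trans to H5, as is usual for such cyclisations; the C5 epimer from attack on the other ring-B face would have to be separated. NaBH4 should give the alcohol F5, NaH/CS2/MeI the xanthate F6, and Bu3SnH/AIBN (Barton–McCombie deoxygenation) removes the oxygen and comes back to the route at ester 15.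

Step 3. Vinyllithium formation from the hindered hydrazone may be incomplete, or the sulfinate by-product may consume the acid chloride and stall the acylation. The fallback sets out from ketone 3: KN(SiMe3)2 and PhNTf2 should give the enol triflate F7; Nozaki–Hiyama–Kishi coupling (CrCl2, NiCl2 cat., DMF) with commercial methyl 5-oxopentanoate should give the hydroxy ester F8 as both carbinol epimers, which is kept neutral to avoid premature lactonisation; Dess–Martin oxidation then comes back to the route at enone 8.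

Step 1. The conjugate addition may proceed with insufficient enantioselectivity, or allylation of the aluminium enolate may be sluggish and poorly diastereoselective. The fallback takes the C8 stereocentre from the chiral pool. It sets out from commercial (R)-(+)-pulegone and comes back to the route at ketone 3: kinetic enolisation with LiN(iPr)2 at the CH2 next to the stereocentre and methylation should give the methylated pulegone F9; a second enolisation and alkylation with allyl bromide anti to the neighbouring methyl group should give the quaternary ketone F10; retro-aldol cleavage of the isopropylidene group (KOH, aqueous ethylene glycol, heat, acetone distilled off) should give 3.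

Further compounds
F1 | step 6 | [(5R,6S)-5,6-dimethyl-6-(prop-2-en-1-yl)cyclohex-1-en-1-yl]methanol | C=CC[C@]1(C)C(CO)=CCC[C@H]1C
F2 | step 6 | (5R,6S)-1-(bromomethyl)-5,6-dimethyl-6-(prop-2-en-1-yl)cyclohex-1-ene | C=CC[C@]1(C)C(CBr)=CCC[C@H]1C
F3 | step 6 | methyl 5-[(5R,6S)-5,6-dimethyl-6-(prop-2-en-1-yl)cyclohex-1-en-1-yl]-2-methyl-3-oxopentanoate (both C2 epimers) | C=CC[C@]1(C)C(CCC(=O)C(C)C(=O)OC)=CCC[C@H]1C
F4 | step 6 | methyl (1R,5S,6R,8aR)-1,5,6-trimethyl-2-oxo-5-(prop-2-en-1-yl)-1,2,3,5,6,7,8,8a-octahydronaphthalene-1-carboxylate | C=CC[C@]1(C)C2=CCC(=O)[C@](C)(C(=O)OC)[C@@H]2CC[C@H]1C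
F5 | step 6 | methyl (1R,5S,6R,8aR)-2-hydroxy-1,5,6-trimethyl-5-(prop-2-en-1-yl)-1,2,3,5,6,7,8,8a-octahydronaphthalene-1-carboxylate (C2 epimers) | C=CC[C@]1(C)C2=CCC(O)[C@](C)(C(=O)OC)[C@@H]2CC[C@H]1C
F6 | step 6 | methyl (1R,5S,6R,8aR)-1,5,6-trimethyl-2-{[(methylsulfanyl)carbonothioyl]oxy}-5-(prop-2-en-1-yl)-1,2,3,5,6,7,8,8a-octahydronaphthalene-1-carboxylate (C2 epimers) | C=CC[C@]1(C)C2=CCC(OC(=S)SC)[C@](C)(C(=O)OC)[C@@H]2CC[C@H]1C
F7 | step 3 | (5R,6S)-5,6-dimethyl-6-(prop-2-en-1-yl)cyclohex-1-en-1-yl trifluoromethanesulfonate | C=CC[C@]1(C)C(OS(=O)(=O)C(F)(F)F)=CCC[C@H]1C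
F8 | step 3 | methyl 5-[(5R,6S)-5,6-dimethyl-6-(prop-2-en-1-yl)cyclohex-1-en-1-yl]-5-hydroxypentanoate (both C5 epimers) | C=CC[C@]1(C)C(C(O)CCCC(=O)OC)=CCC[C@H]1C
F9 | step 1 | (3R)-2,3-dimethyl-6-(propan-2-ylidene)cyclohexan-1-one (C2 epimers) | C[C@@H]1CCC(=C(C)C)C(=O)C1C
F10 | step 1 | (2S,3R)-2,3-dimethyl-2-(prop-2-en-1-yl)-6-(propan-2-ylidene)cyclohexan-1-one | C=CC[C@]1(C)C(=O)C(=C(C)C)CC[C@H]1C
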